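**Retrosynthetic overview**

1. The last bond made is the CH2 bridge between C6 of ring A (the 2-butanoyl-4,4-dimethyl dienone) and the one free carbon of ring B, formed by Mannich base / ortho-quinone methide alkylation after global deprotection.
2. The strategy rests on ring C, the central benzene ring: its C–OH carbon sits between the two carbons bearing the CH2 bridges to rings B and D, and oxygen is on the three alternate carbons. This ring is built, not bought, by fusing a 3-ethoxy-4-(ring B benzyl)cyclobutenone with a (ring D benzyl)-substituted siloxyalkyne.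
3. The cyclobutenone comes from a ring B propanoyl chloride (via its ketene) and ethoxyacetylene. The siloxyalkyne comes from a ring D arylacetic ester by Kowalski ynolate formation; a silyl ynol ether is used because it cannot lose ethylene by retro-ene reaction on heating.
4. Butanoyl groups: rings A and B get theirs early from butyrylphloroglucinol; rings C and D are acylated together after the benzannulation, each at its single free carbon.
5. Ring order: rings A, B and D are bought as phloroglucinols; ring C is the only ring formed (step 10).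

Key step: step 10

Remark: the target has no stereocentre, and ring A is drawn as one tautomer of an enolised triketone. Compounds 15, 20, 27 and 29 are racemic, and their stereocentres disappear later. Abbreviations: ArB = 3-butanoyl-2,4,6-tris(benzyloxy)phenyl; ArD = 2,4,6-tris(benzyloxy)-3-methylphenyl; Bn = benzyl; TIPS = triisopropylsilyl; DTBMP = 2,6-di-tert-butyl-4-methylpyridine.

**Route**

Step 1
Reactants: 1 phloroglucinol; 2 butanoyl chloride
Product: 3 1-(2,4,6-trihydroxyphenyl)butan-1-one (butyrylphloroglucinol)
Conditions: AlCl3, PhNO2, 65 °C; then ice, aq. HCl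
Reagents that add atoms: none
Why: Friedel–Crafts C-acylation of phloroglucinol, which should stop after one acyl group because the ketone is cross-conjugated with the hydroxyl groups and deactivates the ring.

Step 2
Reactants: 3 butyrylphloroglucinol
Product: 4 1-[2,4,6-tris(benzyloxy)phenyl]butan-1-one
Conditions: BnBr, K2CO3, DMF, 70 °C
Reagents that add atoms: benzyl bromide, BrCc1ccccc1
Why: Williamson ether synthesis; carbonate in warm DMF should also alkylate the two hydrogen-bonded ortho hydroxyl groups, and the dipolar aprotic solvent favours O- over C-benzylation.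

Step 3
Reactants: 4 tribenzyl ether ketone; 5 dichloromethyl methyl ether
Product: 6 3-butanoyl-2,4,6-tris(benzyloxy)benzaldehyde
Conditions: TiCl4, CH2Cl2, −78 to −30 °C; then H2O
Reagents that add atoms: water, O
Why: Rieche formylation at one of the two equivalent free ring carbons, each ortho/para to three benzyloxy groups; the first formyl group deactivates the ring against a second, the low temperature spares the benzyl ethers next to the ketone, and a Vilsmeier reagent is avoided because it would need heating on this deactivated ring, where it also attacks the enolisable ketone.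

Step 4
Reactants: 6 aldehyde; 7 Meldrum's acid
Product: 11 3-[3-butanoyl-2,4,6-tris(benzyloxy)phenyl]propanoic acid, via arylidene Meldrum's acid 8 (not isolated), via benzyl Meldrum's acid 9 (not isolated), via arylmethylmalonic acid 10 (not isolated)
Conditions: HCO2H–NEt3 (5:2), 95 °C
Reagents that add atoms: none
Why: Reductive Knoevenagel homologation in one pot (Knoevenagel condensation, conjugate reduction of the arylidene Meldrum's acid by formate, hydrolysis and decarboxylation), which saturates the new C=C without hydrogen gas and so leaves the benzyl ethers and the hindered ketone alone.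

Step 5
Reactants: 11 propanoic acid; 12 ethoxyacetylene
Product: 15 rac-3-ethoxy-4-(ArB-methyl)cyclobut-2-en-1-one, via acid chloride 13 (not isolated), via alkylketene 14 (not isolated)
Conditions: (COCl)2, cat. DMF, CH2Cl2, 0 °C to rt; evaporate; then 12 (3 equiv), NEt3 (slow addition), MeCN, rt
Reagents that add atoms: none
Why: Acid chloride formation, dehydrochlorination to the monoalkylketene and ketene–ynol ether (2+2) cycloaddition, in which the terminal alkyne carbon attacks the ketene carbonyl carbon so that the ethoxy-bearing carbon bonds to the ketene α-carbon; the C4 centre forms as a racemate and is destroyed in step 10, and both ortho positions of ring B are blocked, so 13 cannot cyclise to an indanone.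

Step 6
Reactants: 16 2-methylphloroglucinol
Product: 17 1,3,5-tris(benzyloxy)-2-methylbenzene
Conditions: BnBr, K2CO3, DMF, 60 °C
Reagents that add atoms: benzyl bromide, BrCc1ccccc1
Why: Williamson ether synthesis as in step 2; the three phenols are unhindered and O-benzylation in DMF should outrun C-benzylation of the electron-rich ring.

Step 7
Reactants: 17 tribenzyloxytoluene; 18 ethyl chlorooxoacetate
Product: 19 ethyl 2-oxo-2-[2,4,6-tris(benzyloxy)-3-methylphenyl]acetate
Conditions: TiCl4, CH2Cl2, −78 to −20 °C
Reagents that add atoms: none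
Why: Friedel–Crafts acylation with the activated oxalyl half-ester chloride at one of two equivalent free carbons, each flanked by two benzyloxy groups; the α-keto ester group deactivates the ring against a second acylation.

Step 8
Reactants: 19 aryl glyoxylate
Product: 21 ethyl 2-[2,4,6-tris(benzyloxy)-3-methylphenyl]acetate, via mandelate 20 (not isolated)
Conditions: Et3SiH, TFA, CH2Cl2, 0 °C to rt
Reagents that add atoms: none
Why: Ionic hydrogenation: the protonated aryl ketone is reduced by the silane to mandelate 20, which ionises to a cation stabilised by the three alkoxy groups and is reduced again, so the benzylic C=O becomes CH2 without hydrogen gas and the benzyl ethers stay.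

Step 9
Reactants: 21 arylacetic ester; 22 dibromomethane
Product: 25 triisopropyl{[3-(ArD)prop-1-yn-1-yl]oxy}silane, via dibromoketone enolate 23 (not isolated), via lithium ynolate 24 (not isolated)
Conditions: LiTMP (lithium 2,2,6,6-tetramethylpiperidide, from 2,2,6,6-tetramethylpiperidine and n-BuLi), THF, −78 °C; then n-BuLi, −78 °C to rt; then TIPSCl, −78 °C to rt
Reagents that add atoms: triisopropylsilyl chloride, CC(C)[Si](Cl)(C(C)C)C(C)C
Why: Kowalski ynolate synthesis: LiCHBr2 adds to the ester, enolate 23 undergoes bromine–lithium exchange and 1,2-shift of the arylmethyl group to ynolate 24, and the bulky silyl chloride traps it on oxygen; ring D carries no ketone at this stage, so the strong bases meet only ethers.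

Step 10
Reactants: 15 3-ethoxy-4-(ArB-methyl)cyclobutenone; 25 siloxyalkyne (1.5 equiv)
Product: 30 3-ethoxy-5-(triisopropylsiloxy)-2-(ArB-methyl)-6-(ArD-methyl)phenol, via vinylketene 26 (not isolated), via vinylcyclobutenone 27 (not isolated), via dienylketene 28 (not isolated), via cyclohexadienone 29 (not isolated)
Conditions: PhMe, 110 °C, sealed tube, Ar
Reagents that add atoms: none
Why: Proposed new method: the Danheiser benzannulation is established for 3-alkyl- and 3-arylcyclobutenones with siloxyalkynes, and thermal 4π opening of 3-alkoxycyclobutenones to alkoxyvinylketenes is established in squarate-type ring expansions, but capture of a (2-ethoxyvinyl)ketene by a siloxyalkyne to give a phloroglucinol pattern is an untested combination of the two. Heating should open 15 by conrotatory 4π cleavage of the carbonyl–C4 bond, the benzylic substituent turning outward, to vinylketene 26; the carbon of 25 remote from oxygen attacks the ketene carbonyl carbon and the zwitterion closes to vinylcyclobutenone 27 (stepwise 2+2). Cyclobutenone 27 reopens to dienylketene 28, which closes ring C by thermal disrotatory 6π electrocyclisation between the ketene carbon and the alkene terminus (re-forming the bond broken first) to dienone 29, and tautomerisation gives phenol 30. No stereocentre remains: the C4 centre of 15 and the sp3 centres of 27 and 29 all become aromatic carbons. The step needs one regiochemistry in the ketene–alkyne addition, and the polarisation of the ynol ether against the electrophilic ketene carbon secures it, which puts the OH between the two benzyl carbons and the ethoxy and siloxy groups on either side of the single unsubstituted carbon. The conditions are neutral, so no benzylic cation can scramble the bridges, and benzyl ethers, the ring B ketone and the silyl ynol ether are all stable to them.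

Step 11
Reactants: 30 phenol
Product: 32 1,5-bis(benzyloxy)-3-ethoxy-4-(ArB-methyl)-6-(ArD-methyl)benzene (ring C numbered from the former phenol carbon), via monobenzyl silyl ether 31 (not isolated)
Conditions: BnBr, Cs2CO3, DMF, 40 °C; then TBAF, rt
Reagents that add atoms: benzyl bromide, BrCc1ccccc1
Why: Williamson benzylation of the hindered phenol, then fluoride cleavage of the aryl silyl ether in the presence of excess benzyl bromide, so that the phenoxide set free is O-benzylated at once and ring C never exists as a free resorcinol dianion that could be C-alkylated.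

Step 12
Reactants: 32 protected BCD skeleton; 2 butanoyl chloride (2.5 equiv)
Product: 33 the bis-acylation product of 32, with butanoyl on the free carbon of ring C (between OEt and OBn) and on the free carbon of ring D (between two OBn)
Conditions: TiCl4, DTBMP, CH2Cl2, −78 to −20 °C
Reagents that add atoms: none
Why: Double Friedel–Crafts acylation: rings C and D each have exactly one free carbon, flanked by two alkoxy groups and para to a third, whereas the free carbon of ring B sits on a ring whose alkoxy groups are cross-conjugated with its butanoyl group and is much less nucleophilic; the hindered pyridine base traps HCl so that no protic acid can cleave the electron-rich diarylmethane bridges by ipso protonation.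

Step 13
Reactants: 33 tris-ketone
Product: 34 nonaphenol BCD: three butanoylphloroglucinol rings joined by two CH2 bridges, ring D with methyl, ring B with one free carbon
Conditions: BCl3, C6HMe5, CH2Cl2, −78 °C to rt; then H2O
Reagents that add atoms: none
Why: Lewis-acid ether cleavage: BCl3 removes the eight aryl benzyl ethers at low temperature while pentamethylbenzene traps the benzyl cations, and on warming it dealkylates the ethoxy group through its six-membered chelate with the neighbouring ring C ketone (chelation-assisted dealkylation); every ring now carries an acyl group, which makes the CH2 bridges resistant to acid.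

Step 14
Reactants: 34 nonaphenol; 35 bis(dimethylamino)methane (1.05 equiv)
Product: 36 ring B Mannich base, with CH2NMe2 on the former free carbon of ring B
Conditions: 1,4-dioxane, rt
Reagents that add atoms: none
Why: Phenolic Mannich reaction: the acidic acylphloroglucinol protonates the aminal to the dimethyl(methylidene)ammonium ion, which substitutes the only aromatic C–H of 34; every other ring carbon is blocked, so the aminomethyl group can go to one place only.

Step 15
Reactants: 3 butyrylphloroglucinol; 37 iodomethane (2 equiv)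
Product: 38 2-butanoyl-3,5-dihydroxy-4,4-dimethylcyclohexa-2,5-dien-1-one (butyrylfilicinic acid)
Conditions: NaOMe, MeOH, 0 °C to rt
Reagents that add atoms: none
Why: Dearomatising double C-methylation of the acylphloroglucinol polyanion at one ring carbon, the classical preparation of acylfilicinic acids; the stoichiometry is held at two equivalents and 38 is separated from mono-, 3,5-di- and trimethylated by-products.

Step 16
Reactants: 36 Mannich base; 38 butyrylfilicinic acid (2 equiv)
Product: 40 target CNP0246352.0, via ortho-quinone methide 39 (not isolated)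
Conditions: 1,4-dioxane, 70 °C, Ar
Reagents that add atoms: none
Why: Alkylation of a cyclic β-triketone by a phenolic Mannich base: 38, a vinylogous acid, protonates the amine, loss of dimethylamine gives ortho-quinone methide 39, and C6 of 38, the only nucleophilic carbon of the enolised triketone, adds in a Michael reaction that re-aromatises ring B and closes the last CH2 bridge.

**Compound list**

1 | phloroglucinol | Oc1cc(O)cc(O)c1 | starting material
2 | butanoyl chloride | CCCC(Cl)=O | starting material
3 | 1-(2,4,6-trihydroxyphenyl)butan-1-one | CCCC(=O)c1c(O)cc(O)cc1O | intermediate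
4 | 1-[2,4,6-tris(benzyloxy)phenyl]butan-1-one | CCCC(=O)c1c(OCc2ccccc2)cc(OCc2ccccc2)cc1OCc1ccccc1 | intermediate
5 | dichloromethyl methyl ether | COC(Cl)Cl | starting material
6 | 3-butanoyl-2,4,6-tris(benzyloxy)benzaldehyde | CCCC(=O)c1c(OCc2ccccc2)cc(OCc2ccccc2)c(C=O)c1OCc1ccccc1 | intermediate
7 | Meldrum's acid (2,2-dimethyl-1,3-dioxane-4,6-dione) | CC1(C)OC(=O)CC(=O)O1 | starting material
8 | 5-(ArB-methylidene)-2,2-dimethyl-1,3-dioxane-4,6-dione | CCCC(=O)c1c(OCc2ccccc2)cc(OCc2ccccc2)c(C=C2C(=O)OC(C)(C)OC2=O)c1OCc1ccccc1 | intermediate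
9 | 5-(ArB-methyl)-2,2-dimethyl-1,3-dioxane-4,6-dione | CCCC(=O)c1c(OCc2ccccc2)cc(OCc2ccccc2)c(CC2C(=O)OC(C)(C)OC2=O)c1OCc1ccccc1 | intermediate
10 | 2-(ArB-methyl)propanedioic acid | CCCC(=O)c1c(OCc2ccccc2)cc(OCc2ccccc2)c(CC(C(=O)O)C(=O)O)c1OCc1ccccc1 | intermediate
11 | 3-[3-butanoyl-2,4,6-tris(benzyloxy)phenyl]propanoic acid | CCCC(=O)c1c(OCc2ccccc2)cc(OCc2ccccc2)c(CCC(=O)O)c1OCc1ccccc1 | intermediate
12 | ethoxyacetylene | CCOC#C | starting material
13 | 3-(ArB)propanoyl chloride | CCCC(=O)c1c(OCc2ccccc2)cc(OCc2ccccc2)c(CCC(=O)Cl)c1OCc1ccccc1 | intermediate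
14 | 3-(ArB)prop-1-en-1-one (alkylketene) | CCCC(=O)c1c(OCc2ccccc2)cc(OCc2ccccc2)c(CC=C=O)c1OCc1ccccc1 | intermediate
15 | rac-3-ethoxy-4-(ArB-methyl)cyclobut-2-en-1-one | CCOC1=CC(=O)C1Cc1c(OCc2ccccc2)cc(OCc2ccccc2)c(C(=O)CCC)c1OCc1ccccc1 | intermediate
16 | 2-methylphloroglucinol | Cc1c(O)cc(O)cc1O | starting material
17 | 1,3,5-tris(benzyloxy)-2-methylbenzene | Cc1c(OCc2ccccc2)cc(OCc2ccccc2)cc1OCc1ccccc1 | intermediate
18 | ethyl chlorooxoacetate | CCOC(=O)C(Cl)=O | starting material
19 | ethyl 2-oxo-2-[2,4,6-tris(benzyloxy)-3-methylphenyl]acetate | CCOC(=O)C(=O)c1c(OCc2ccccc2)cc(OCc2ccccc2)c(C)c1OCc1ccccc1 | intermediate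
20 | rac-ethyl 2-hydroxy-2-[2,4,6-tris(benzyloxy)-3-methylphenyl]acetate | CCOC(=O)C(O)c1c(OCc2ccccc2)cc(OCc2ccccc2)c(C)c1OCc1ccccc1 | intermediate
21 | ethyl 2-[2,4,6-tris(benzyloxy)-3-methylphenyl]acetate | CCOC(=O)Cc1c(OCc2ccccc2)cc(OCc2ccccc2)c(C)c1OCc1ccccc1 | intermediate
22 | dibromomethane | BrCBr | starting material
23 | lithium enolate of 1,1-dibromo-3-(ArD)propan-2-one | [Li+].[O-]C(Cc1c(OCc2ccccc2)cc(OCc2ccccc2)c(C)c1OCc1ccccc1)=C(Br)Br | intermediate
24 | lithium 3-(ArD)prop-1-yn-1-olate | [Li+].[O-]C#CCc1c(OCc2ccccc2)cc(OCc2ccccc2)c(C)c1OCc1ccccc1 | intermediate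
25 | triisopropyl{[3-(ArD)prop-1-yn-1-yl]oxy}silane | CC(C)[Si](OC#CCc1c(OCc2ccccc2)cc(OCc2ccccc2)c(C)c1OCc1ccccc1)(C(C)C)C(C)C | intermediate
26 | (3Z)-3-ethoxy-5-(ArB)penta-1,3-dien-1-one (vinylketene) | O=C=C/C(OCC)=C/Cc1c(OCc2ccccc2)cc(OCc2ccccc2)c(C(=O)CCC)c1OCc1ccccc1 | intermediate
27 | rac-2-(ArD-methyl)-3-(triisopropylsiloxy)-4-[(1Z)-1-ethoxy-3-(ArB)prop-1-enyl]cyclobut-2-en-1-one | O=C1C(Cc2c(OCc3ccccc3)cc(OCc3ccccc3)c(C)c2OCc2ccccc2)=C(O[Si](C(C)C)(C(C)C)C(C)C)C1/C(OCC)=C/Cc1c(OCc2ccccc2)cc(OCc2ccccc2)c(C(=O)CCC)c1OCc1ccccc1 | intermediate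
28 | 2-(ArD-methyl)-3-(triisopropylsiloxy)-5-ethoxy-7-(ArB)hepta-1,3,5-trien-1-one (dienylketene, ketene carbon and ethoxyalkene cis across the central C=C) | O=C=C(Cc1c(OCc2ccccc2)cc(OCc2ccccc2)c(C)c1OCc1ccccc1)/C(O[Si](C(C)C)(C(C)C)C(C)C)=C\C(OCC)=C\Cc1c(OCc2ccccc2)cc(OCc2ccccc2)c(C(=O)CCC)c1OCc1ccccc1 | intermediate
29 | rac-5-ethoxy-3-(triisopropylsiloxy)-6-(ArB-methyl)-2-(ArD-methyl)cyclohexa-2,4-dien-1-one | O=C1C(Cc2c(OCc3ccccc3)cc(OCc3ccccc3)c(C)c2OCc2ccccc2)=C(O[Si](C(C)C)(C(C)C)C(C)C)C=C(OCC)C1Cc1c(OCc2ccccc2)cc(OCc2ccccc2)c(C(=O)CCC)c1OCc1ccccc1 | intermediate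
30 | 3-ethoxy-5-(triisopropylsiloxy)-2-(ArB-methyl)-6-(ArD-methyl)phenol | CCOc1cc(O[Si](C(C)C)(C(C)C)C(C)C)c(Cc2c(OCc3ccccc3)cc(OCc3ccccc3)c(C)c2OCc2ccccc2)c(O)c1Cc1c(OCc2ccccc2)cc(OCc2ccccc2)c(C(=O)CCC)c1OCc1ccccc1 | intermediate
31 | benzyl ether of 30 at the phenol oxygen, silyl ether retained | CCOc1cc(O[Si](C(C)C)(C(C)C)C(C)C)c(Cc2c(OCc3ccccc3)cc(OCc3ccccc3)c(C)c2OCc2ccccc2)c(OCc2ccccc2)c1Cc1c(OCc2ccccc2)cc(OCc2ccccc2)c(C(=O)CCC)c1OCc1ccccc1 | intermediate
32 | 1,5-bis(benzyloxy)-3-ethoxy-4-(ArB-methyl)-6-(ArD-methyl)benzene | CCOc1cc(OCc2ccccc2)c(Cc2c(OCc3ccccc3)cc(OCc3ccccc3)c(C)c2OCc2ccccc2)c(OCc2ccccc2)c1Cc1c(OCc2ccccc2)cc(OCc2ccccc2)c(C(=O)CCC)c1OCc1ccccc1 | intermediate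
33 | 32 with butanoyl on the free carbon of ring C and on the free carbon of ring D | CCOc1c(C(=O)CCC)c(OCc2ccccc2)c(Cc2c(OCc3ccccc3)c(C(=O)CCC)c(OCc3ccccc3)c(C)c2OCc2ccccc2)c(OCc2ccccc2)c1Cc1c(OCc2ccccc2)cc(OCc2ccccc2)c(C(=O)CCC)c1OCc1ccccc1 | intermediate
34 | nonaphenol BCD (all ethers of 33 cleaved) | CCCC(=O)c1c(O)cc(O)c(Cc2c(O)c(Cc3c(O)c(C)c(O)c(C(=O)CCC)c3O)c(O)c(C(=O)CCC)c2O)c1O | intermediate
35 | bis(dimethylamino)methane | CN(C)CN(C)C | starting material
36 | 34 with CH2NMe2 on the free carbon of ring B | CCCC(=O)c1c(O)c(CN(C)C)c(O)c(Cc2c(O)c(Cc3c(O)c(C)c(O)c(C(=O)CCC)c3O)c(O)c(C(=O)CCC)c2O)c1O | intermediate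
37 | iodomethane | CI | starting material
38 | 2-butanoyl-3,5-dihydroxy-4,4-dimethylcyclohexa-2,5-dien-1-one | CCCC(=O)C1=C(O)C(C)(C)C(O)=CC1=O | intermediate
39 | ortho-quinone methide of ring B (exocyclic CH2 and adjacent ring C=O) | C=C1C(=O)C(Cc2c(O)c(Cc3c(O)c(C)c(O)c(C(=O)CCC)c3O)c(O)c(C(=O)CCC)c2O)=C(O)C(C(=O)CCC)=C1O | intermediate
40 | CNP0246352.0 | CCCC(=O)C1=C(O)C(C)(C)C(O)=C(Cc2c(O)c(Cc3c(O)c(Cc4c(O)c(C)c(O)c(C(=O)CCC)c4O)c(O)c(C(=O)CCC)c3O)c(O)c(C(=O)CCC)c2O)C1=O | target

**Step count**

Total: 16 steps. Longest linear sequence: 11 steps (steps 1, 2, 3, 4, 5, 10, 11, 12, 13, 14, 16).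

**Steps most likely to fail**

Step 10 (proposed new method). The ethoxy group makes 15 a vinylogous ester, which may raise the ring-opening temperature to a point where the (2-ethoxyvinyl)ketene dimerises or acylates the product phenol faster than the siloxyalkyne intercepts it. The sequence may also stall at the vinylcyclobutenone. The fallback drops the benzannulation and builds the two bridges one at a time on free acylphloroglucinols by known Mannich base / ortho-quinone methide alkylation. It sets out from 16, 2, 3 and 35 and comes back at 34.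
- 16 is C-acylated with 2 (AlCl3, PhNO2) to 1-(2,4,6-trihydroxy-3-methylphenyl)butan-1-one F1.
- 35 in dioxane at rt converts the only free ring carbon of F1 into the dimethylaminomethyl Mannich base F2.
- Heating F2 with a fivefold excess of 3 in dioxane gives the methylene-bridged C–D dimer F3; the excess limits double alkylation of 3.
- F3 has one free ring carbon, on ring C, which 35 converts into Mannich base F4.
- Heating F4 with excess 3 gives 34, and the route continues at step 14.

Step 12. Acid may cleave or exchange the electron-rich diarylmethane bridges (ipso protonation or ipso acylation), and benzyl ethers may be lost before both hindered carbons are acylated. The fallback sets out from 32 and comes back at 33. It installs each butanoyl group as a formyl group first, using a weak electrophile and no strong Lewis acid.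
- Vilsmeier–Haack formylation (POCl3, DMF, 0 °C to rt) of the two activated free carbons gives dialdehyde F5; at this temperature the hindered ring B ketone and the deactivated ring B carbon should not react.
- n-PrMgBr in THF at −78 °C adds to the two aldehydes in preference to the di-ortho-substituted ketone and gives bis-carbinol F6 as a diastereomer mixture.
- Dess–Martin periodinane in CH2Cl2 oxidises both benzylic alcohols to give 33.

Step 16. Heating the polyphenol with amine may fragment the existing CH2 bridges by retro-Michael loss of an acylphloroglucinol and let them recombine (bridge exchange), and 38 may be alkylated on oxygen. The fallback reverses the roles so that the electrophile is generated on ring A under milder conditions. It sets out from 38 and 34 (step 14 is skipped) and comes back at 40.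
- 38 with 35 in CH2Cl2 at 0 °C gives 2-butanoyl-6-[(dimethylamino)methyl]-3,5-dihydroxy-4,4-dimethylcyclohexa-2,5-dien-1-one F7.
- F7 loses dimethylamine readily to the exo-methylene triketone, and stirring it with 34 in dioxane–AcOH at rt to 40 °C lets the only free ring carbon of 34 add in a Michael reaction to give 40.

**Further compounds**

F1 | step 10 | 1-(2,4,6-trihydroxy-3-methylphenyl)butan-1-one | CCCC(=O)c1c(O)cc(O)c(C)c1O
F2 | step 10 | 1-{3-[(dimethylamino)methyl]-2,4,6-trihydroxy-5-methylphenyl}butan-1-one | CCCC(=O)c1c(O)c(CN(C)C)c(O)c(C)c1O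
F3 | step 10 | methylene-bridged C–D dimer of butyrylphloroglucinol and F1 | CCCC(=O)c1c(O)cc(O)c(Cc2c(O)c(C)c(O)c(C(=O)CCC)c2O)c1O
F4 | step 10 | F3 with CH2NMe2 on the free carbon of ring C | CCCC(=O)c1c(O)c(CN(C)C)c(O)c(Cc2c(O)c(C)c(O)c(C(=O)CCC)c2O)c1O
F5 | step 12 | 32 with formyl on the free carbons of rings C and D | CCOc1c(C=O)c(OCc2ccccc2)c(Cc2c(OCc3ccccc3)c(C=O)c(OCc3ccccc3)c(C)c2OCc2ccccc2)c(OCc2ccccc2)c1Cc1c(OCc2ccccc2)cc(OCc2ccccc2)c(C(=O)CCC)c1OCc1ccccc1
F6 | step 12 | 32 with 1-hydroxybutyl on the free carbons of rings C and D (diastereomer mixture) | CCOc1c(C(O)CCC)c(OCc2ccccc2)c(Cc2c(OCc3ccccc3)c(C(O)CCC)c(OCc3ccccc3)c(C)c2OCc2ccccc2)c(OCc2ccccc2)c1Cc1c(OCc2ccccc2)cc(OCc2ccccc2)c(C(=O)CCC)c1OCc1ccccc1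
F7 | step 16 | 2-butanoyl-6-[(dimethylamino)methyl]-3,5-dihydroxy-4,4-dimethylcyclohexa-2,5-dien-1-one | CCCC(=O)C1=C(O)C(C)(C)C(O)=C(CN(C)C)C1=O
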